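## Structural features

The target is a 7,7′-epoxylignan built on one oxolane ring (O1, C2, C3, C4, C5). C2 and C5 each carry a 4-hydroxy-3-methoxyphenyl (guaiacyl) ring, C3 carries CH3 and a tertiary OH, and C4 carries CH3 and H. All four ring carbons are contiguous stereocentres, (2R,3S,4S,5S): with the C2 aryl group up, C3-CH3 is up, C3-OH is down, C4-CH3 is down and the C5 aryl group is down. The aryl groups are therefore 2,5-trans, each aryl group is cis to the neighbouring methyl group, the methyl groups are trans, and C3-OH is trans to the C2 aryl group and cis to C4-CH3. Without the hydroxyl the skeleton would have twofold rotational symmetry. Because the two aryl rings are identical, one aldehyde can supply both.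

This cis,trans,cis array is the sterically least relaxed one and has to be made under kinetic control. Both O1–C bonds are p-hydroxybenzylic. They ionise with acid or open through quinone methides with base, which would epimerise C2 and C5 or lead to aryltetralins. The tertiary alcohol can dehydrate, and the free guaiacol rings are sensitive to electrophiles and oxidants.

The real difficulty is the fully substituted carbinol C3 wedged between the benzylic ether carbon C2 and C4, together with the two kinetic cis relations (C2 aryl/C3-CH3 and C4-CH3/C5 aryl).

The key step exploits four features: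
- C2–C3–C4 can be read as an allyl unit and C5=O1 as an aldehyde.
- The oxygen on the central carbon C3 can stand for a silicon atom that has migrated there from C2.
- The electron-rich aryl ring on C2 makes C2 the natural resting place of positive charge.
- The pattern Si(OH)/C4-CH3 cis, C4-CH3/C5-aryl cis, Si(OH)/C2-aryl trans is what anti attack, syn-selective addition and anti ring closure of a (Z)-crotylsilane deliver.

## Logic of the disconnections

**9 to 8.** Cut: the two phenolic O–H bonds become O–CH2Ph bonds. Reason: free p-hydroxybenzylic ethers open through quinone methides, so the phenols stay masked until the end. Gain: C2 and C5 are configurationally safe in every earlier step. Demand: a neutral unmasking that spares the two ring C–O bonds.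

**8 to 7.** Cut: C3–O, replaced by C3–Si. Reason: a silyl group can be carried into C3 by a carbon–carbon bond-forming event and turned into OH with retention. Gain: the tertiary carbinol no longer depends on a face-selective addition to a crowded ring. Demand: a nucleophilic, non-electrophilic oxidation of a hindered tertiary silane that is β to O1, without β-elimination.

**7 to 6 + 1 (key).** Cut: C4–C5 and O1–C2, so the ring falls into the two-atom unit C5=O1 and the three-carbon unit C2–C3–C4. Reason: these two bonds carry all four stereocentres, and one C–Si stereocentre in an acyclic precursor can dictate them. Gain: a tetrasubstituted ring with a fully substituted centre becomes one achiral compound, used for the second time, plus one compound with a single stereocentre. Demand: anti attack relative to silicon, syn addition to the carbonyl group, a 1,2-silyl shift onto C3, and ring closure faster than loss of silicon. In one sentence: (3+2) annulation of 1 with 6.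

**6 to 4 (through 5).** Cut: C2–Si and one C–H bond of the methyl group on C4, that is, H–Si is removed 1,4. Reason: the required (Z) geometry, with the methyl group cis to the bulky C2, is contra-steric for acyclic transition states but is the natural outcome of addition to a cisoid diene. Gain: the only stereocentre set by catalysis is traced to an achiral diene. Demand: silicon must go to the benzylic terminus, with face selection by a chiral ligand and no syn–anti exchange.

**4 to 3.** Cut: the terminal C=CH2 bond. Reason and gain: a one-carbon olefination of a conjugated carbonyl group. Demand: none beyond retention of the (E) geometry.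

**3 to 1 + 2.** Cut: the C=C bond between the future C2 and the future C3. Reason: crossed aldol condensation of a non-enolisable partner. Gain: two commercial compounds. Demand: (E) selectivity, which conjugation and sterics provide.

## Other disconnections considered

**Alternative 1:** the first that comes to mind. Cut C3–CH3. The forward key step adds a methyl organometallic to the oxolan-3-one A1. Three things weigh against it:
- A1 has two enolisable α-centres (C2, benzylic and α-oxy, and C4) whose required 2,5-trans/4,5-cis arrangement is the less stable one, so basic nucleophiles threaten both.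
- The methyl group would have to enter syn to the adjacent C2 aryl group, and nothing in A1 clearly biases that face against the one flanked by C4-CH3.
- A1 itself needs three stereocentres set beforehand, so the hard part is only postponed.

**Alternative 2:** hidden symmetry. Cut O1–C5 and C4–H. The forward key step is 5-endo haloetherification of the ene-diol A3 followed by radical reduction, with A3 coming from the symmetric diene A2. The entry is attractive, but the plan has three weaknesses:
- The C2/C3 relation of the target corresponds to an anti diol of the (E)-alkene. Direct syn dihydroxylation therefore gives the wrong diastereomer, and an epoxidation/hydrolysis detour is required.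
- C5 and C4 are then set in two separate events, a face choice in the cyclisation and a hydrogen-atom transfer to a planar radical, without a strong controlling element.
- The route passes through a labile tertiary halide β to oxygen.

The chosen plan sets the same centres in one stereospecific event and is shorter.

**Alternative 3:** another (3+2). Cut C3–C4 and O1–C5. The forward key step is a Lewis-acid annulation of the α-silyloxy ketone A4 with the styrene A5, in which alkene attack on C3=O is followed by capture of the C5 benzylic cation by the C2 oxygen. It joins two phenylpropanoid halves at the biogenetic bond. However, the ring closes on a free benzylic cation at C5 with no β-substituent to steer it, so mechanism and sterics point to the 4,5-trans relation and the target is 4,5-cis. In addition, a methyl ketone is a much weaker electrophile than an aldehyde, and the C2/C3 relation needs Felkin–Anh rather than chelate control under Lewis-acid conditions. In the chosen plan the cis relation comes from a syn-selective carbonyl addition, and the ring closure is steered by silicon.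

Key step: step 4

Assumption: the sense of induction of the chiral monophosphine in step 3 cannot be derived from the structure alone. The enantiomer of the ligand is to be chosen so that it favours the (R)-silane.

## Steps

Step 1
Reactants: 1 4-(benzyloxy)-3-methoxybenzaldehyde; 2 propanal
Product: 3 (2E)-3-[4-(benzyloxy)-3-methoxyphenyl]-2-methylprop-2-enal
Conditions: NaOH (cat.), MeOH/H2O, slow addition of 2, 0 °C to rt
Reagents that add atoms: none
Why: Crossed aldol condensation of a non-enolisable electron-rich benzaldehyde with propanal, and slow addition suppresses self-condensation of 2. E1cB dehydration gives the conjugated (E)-enal with the aryl group trans to CHO.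

Step 2
Reactants: 3 (2E)-3-[4-(benzyloxy)-3-methoxyphenyl]-2-methylprop-2-enal
Product: 4 1-(benzyloxy)-2-methoxy-4-[(1E)-2-methylbuta-1,3-dien-1-yl]benzene
Conditions: Ph3PCH3Br, KOt-Bu, THF, 0 °C to rt
Reagents that add atoms: methyltriphenylphosphonium bromide, C[P+](c1ccccc1)(c1ccccc1)c1ccccc1.[Br-]
Why: Wittig methylenation of an enal occurs 1,2 and does not touch the existing (E)-alkene or the benzyl ether.

Step 3
Reactants: 4 1-(benzyloxy)-2-methoxy-4-[(1E)-2-methylbuta-1,3-dien-1-yl]benzene
Product: 6 {(1R,2Z)-1-[4-(benzyloxy)-3-methoxyphenyl]-2-methylbut-2-en-1-yl}dimethyl(phenyl)silane, via dichlorosilane adduct 5 (not isolated)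
Conditions: PhSiHCl2, [PdCl(C3H5)]2 (0.5 mol %), the appropriate enantiomer of 2-(diphenylphosphino)-2′-methoxy-1,1′-binaphthyl (MeO-MOP, 2 mol %), toluene, 0 to 20 °C; then MeMgBr, Et2O, 0 °C to rt
Reagents that add atoms: dichloro(phenyl)silane, Cl[SiH](Cl)c1ccccc1; methylmagnesium bromide, C[Mg]Br
Why: Palladium-catalysed asymmetric 1,4-hydrosilylation of a 1-aryl-1,3-diene, in which H–Pd formed from zerovalent palladium adds to the terminal CH2 of the cisoid diene to give an anti-methyl π-allyl complex, and silicon is transferred to the benzylic terminus before syn–anti exchange, which fixes the (Z)-alkene. The monodentate chiral phosphine selects the diene face and so sets C2 as (R). Exhaustive methylation of the Si–Cl bonds does not touch the stereocentre.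

Step 4
Reactants: 6 {(1R,2Z)-1-[4-(benzyloxy)-3-methoxyphenyl]-2-methylbut-2-en-1-yl}dimethyl(phenyl)silane; 1 4-(benzyloxy)-3-methoxybenzaldehyde
Product: 7 {(2R,3S,4S,5S)-2,5-bis[4-(benzyloxy)-3-methoxyphenyl]-3,4-dimethyloxolan-3-yl}dimethyl(phenyl)silane
Conditions: BF3·OEt2 (1.1 equiv), 2,6-di-tert-butyl-4-methylpyridine (0.2 equiv), CH2Cl2, −78 °C; Et3N quench at −78 °C
Reagents that add atoms: none
Why: Proposed new method: BF3-bound 1 is attacked by C4 of 6 on the alkene face anti to the C2–Si bond (anti SE2′) to give a tertiary β-silyl cation at C3, the silyl group then shifts suprafacially from C2 to C3 because the charge ends on the p-benzyloxybenzylic C2, and the boron alkoxide on C5 closes the O1–C2 bond. The closest known reaction type is the Lewis-acid-promoted (3+2) annulation of chiral crotylsilanes with aldehydes to 3-silyloxolanes through a 1,2-silyl shift, which has not been shown for α-aryl-β-methyl crotylsilanes or for a fully substituted C–Si centre, hence the label. The single ring closes by 5-exo-trig capture of the quinoid benzylic cation (seen from the bridged form, anti opening of the siliranium ion at C2). C3 and C4: C5 and Si add anti across the (Z)-alkene, so Si ends cis to C4-CH3, and the absolute sense is relayed from C2 of 6 because A(1,3) strain between C4-CH3 and the C2 substituents leaves only the conformer with C2–H in the alkene plane and C2–Si perpendicular to it. C5: in the open antiperiplanar transition state the aryl group of 1 avoids C4-CH3 and the silyl-bearing C2 and lies over the small C3-CH3, which is the syn mode and gives C4-CH3/C5-aryl cis. C2: oxygen enters anti to silicon, since β-silicon hyperconjugation holds the C3–Si bond parallel to the empty orbital, with the aryl group in the outside position, so C2 is inverted relative to 6 and its aryl group ends trans to Si and cis to C3-CH3, and the steric bias (SiMe2Ph larger than CH3) points the same way should the cation rotate. The step needs ring closure to outrun loss of silicon, which is secured because the charge drained into the aryl ring lowers the electrophilicity of silicon, the closure is intramolecular, BF3 supplies no free halide, and −78 °C with a cold amine quench limits re-ionisation of 7.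

Step 5
Reactants: 7 {(2R,3S,4S,5S)-2,5-bis[4-(benzyloxy)-3-methoxyphenyl]-3,4-dimethyloxolan-3-yl}dimethyl(phenyl)silane
Product: 8 (2R,3S,4S,5S)-2,5-bis[4-(benzyloxy)-3-methoxyphenyl]-3,4-dimethyloxolan-3-ol
Conditions: t-BuOOH, KH, NMP, 0 °C to rt; then Bu4NF, 70 °C
Reagents that add atoms: tert-butyl hydroperoxide, CC(C)(C)OO
Why: Tamao–Fleming oxidation in its nucleophilic form (hydroperoxide anion and fluoride), devised for hindered phenylsilanes, which avoids the electrophilic dearylation reagents that would attack the electron-rich arenes. Carbon migrates from silicon to oxygen with retention, so C3 keeps the (S) geometry of the target. With the phenols benzylated, no quinone methide can form in base.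

Step 6
Reactants: 8 (2R,3S,4S,5S)-2,5-bis[4-(benzyloxy)-3-methoxyphenyl]-3,4-dimethyloxolan-3-ol
Product: 9 (2R,3S,4S,5S)-2,5-bis(4-hydroxy-3-methoxyphenyl)-3,4-dimethyloxolan-3-ol
Conditions: H2 (1 atm), Pd/C, EtOAc/EtOH, rt, stopped at full conversion
Reagents that add atoms: none
Why: Catalytic hydrogenolysis of aryl benzyl ethers under neutral conditions. The unhindered primary O–CH2Ph bonds should be cleaved faster than the two secondary ring C–O bonds, which are flanked by substituents, and no acid or base is present to epimerise C2 or C5.

## Compound list

1 | 4-(benzyloxy)-3-methoxybenzaldehyde | COc1cc(C=O)ccc1OCc1ccccc1 | starting material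
2 | propanal | CCC=O | starting material
3 | (2E)-3-[4-(benzyloxy)-3-methoxyphenyl]-2-methylprop-2-enal | O=C/C(C)=C/c1ccc(OCc2ccccc2)c(OC)c1 | intermediate
4 | 1-(benzyloxy)-2-methoxy-4-[(1E)-2-methylbuta-1,3-dien-1-yl]benzene | C=C/C(C)=C/c1ccc(OCc2ccccc2)c(OC)c1 | intermediate
5 | {(1R,2Z)-1-[4-(benzyloxy)-3-methoxyphenyl]-2-methylbut-2-en-1-yl}dichloro(phenyl)silane | C/C=C(/C)[C@H](c1ccc(OCc2ccccc2)c(OC)c1)[Si](Cl)(Cl)c1ccccc1 | intermediate
6 | {(1R,2Z)-1-[4-(benzyloxy)-3-methoxyphenyl]-2-methylbut-2-en-1-yl}dimethyl(phenyl)silane | C/C=C(/C)[C@H](c1ccc(OCc2ccccc2)c(OC)c1)[Si](C)(C)c1ccccc1 | intermediate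
7 | {(2R,3S,4S,5S)-2,5-bis[4-(benzyloxy)-3-methoxyphenyl]-3,4-dimethyloxolan-3-yl}dimethyl(phenyl)silane | COc1cc([C@H]2O[C@H](c3ccc(OCc4ccccc4)c(OC)c3)[C@@](C)([Si](C)(C)c3ccccc3)[C@H]2C)ccc1OCc1ccccc1 | intermediate
8 | (2R,3S,4S,5S)-2,5-bis[4-(benzyloxy)-3-methoxyphenyl]-3,4-dimethyloxolan-3-ol | COc1cc([C@H]2O[C@H](c3ccc(OCc4ccccc4)c(OC)c3)[C@@](C)(O)[C@H]2C)ccc1OCc1ccccc1 | intermediate
9 | (2R,3S,4S,5S)-2,5-bis(4-hydroxy-3-methoxyphenyl)-3,4-dimethyloxolan-3-ol | COc1cc([C@H]2O[C@H](c3ccc(O)c(OC)c3)[C@@](C)(O)[C@H]2C)ccc1O | target

## Step count and least certain steps

Total step count: 6. Longest linear sequence: 6 steps (1, 3, 4, 6, 7, 8, 9). Compound 1 enters twice, in step 1 and in step 4.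

**Step 4 (key step, labelled).**
What may go wrong:
- Loss of the silyl group from the cation before the ring closes (the Hosomi–Sakurai pathway).
- Re-ionisation of the O1–C2 bond of the product under BF3, followed by desilylation, Friedel–Crafts closure onto the C5 aryl ring, or epimerisation.
- Erosion of the syn mode at C5, because (Z)-crotylsilanes are less syn-selective than their (E) isomers.

The cause in each case is the high stability of the benzylic cation.

Fallback (known chemistry), from 6 and 1 back to 8. The silyl loss is accepted on purpose. TiCl4 in CH2Cl2 at −78 °C runs the anti-SE2′ Hosomi–Sakurai reaction, which should give (1S,2R,3E)-1,4-bis[4-(benzyloxy)-3-methoxyphenyl]-2,3-dimethylbut-3-en-1-ol F1 with the same C4 and C5 centres. A Shi epoxidation follows (chiral ketone enantiomer matched to the required alkene face, KHSO5 as Oxone, K2CO3 buffer) and gives (1S,2S)-1-[4-(benzyloxy)-3-methoxyphenyl]-2-{(2S,3S)-3-[4-(benzyloxy)-3-methoxyphenyl]-2-methyloxiran-2-yl}propan-1-ol F2. Mild acid (pyridinium p-toluenesulfonate, CH2Cl2, 0 °C) then lets the C5 hydroxyl open the epoxide at benzylic C2 with inversion (5-endo) to reach 8.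

**Step 3.**
What may go wrong:
- Insufficient face selection by the ligand on an acyclic diene.
- Delivery of silicon to the other allyl terminus.
- Syn–anti exchange of the π-allyl complex, which would erode the (Z) geometry.

The 2-methyl group changes the allyl complex relative to simple 1-arylbutadienes.

Fallback, from 1 back to 6. Addition of PhMe2SiLi (THF, −78 °C, cold quench to suppress Brook rearrangement) gives racemic [4-(benzyloxy)-3-methoxyphenyl][dimethyl(phenyl)silyl]methanol F3. HCl in dioxane/CH2Cl2 at 0 °C then gives racemic {[4-(benzyloxy)-3-methoxyphenyl](chloro)methyl}dimethyl(phenyl)silane F4. An enantioconvergent nickel-catalysed reductive alkenylation of F4 (NiCl2(dme), chiral bis(oxazoline), Mn, NMP) with commercial (Z)-2-bromobut-2-ene forms the C2–C3 bond, sets C2 by ligand control, and takes the alkene geometry from the bromide.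

**Step 5.**
What may go wrong:
- Slow attack at the crowded tertiary silicon.
- Fluoride-triggered β-elimination of silicon and O1, which would open the ring. The C2–O1 bond is benzylic and lies β to silicon.

Fallback, from 7 back to 8. The two events are separated. KOt-Bu in wet DMSO at rt removes only the phenyl group, without fluoride, to give {(2R,3S,4S,5S)-2,5-bis[4-(benzyloxy)-3-methoxyphenyl]-3,4-dimethyloxolan-3-yl}dimethylsilanol F5. F5 is isolated and then oxidised under classical Tamao conditions for heteroatom-substituted silanes (H2O2, KF, KHCO3, THF/MeOH, rt) with retention at C3.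

## Further compounds

F1 | step 4 | (1S,2R,3E)-1,4-bis[4-(benzyloxy)-3-methoxyphenyl]-2,3-dimethylbut-3-en-1-ol | O[C@H](c1ccc(OCc2ccccc2)c(OC)c1)[C@H](C)/C(C)=C/c1ccc(OCc2ccccc2)c(OC)c1
F2 | step 4 | (1S,2S)-1-[4-(benzyloxy)-3-methoxyphenyl]-2-{(2S,3S)-3-[4-(benzyloxy)-3-methoxyphenyl]-2-methyloxiran-2-yl}propan-1-ol | O[C@H](c1ccc(OCc2ccccc2)c(OC)c1)[C@H](C)[C@]1(C)O[C@H]1c1ccc(OCc2ccccc2)c(OC)c1
F3 | step 3 | racemic [4-(benzyloxy)-3-methoxyphenyl][dimethyl(phenyl)silyl]methanol | COc1cc(C(O)[Si](C)(C)c2ccccc2)ccc1OCc1ccccc1
F4 | step 3 | racemic {[4-(benzyloxy)-3-methoxyphenyl](chloro)methyl}dimethyl(phenyl)silane | COc1cc(C(Cl)[Si](C)(C)c2ccccc2)ccc1OCc1ccccc1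
F5 | step 5 | {(2R,3S,4S,5S)-2,5-bis[4-(benzyloxy)-3-methoxyphenyl]-3,4-dimethyloxolan-3-yl}dimethylsilanol | COc1cc([C@H]2O[C@H](c3ccc(OCc4ccccc4)c(OC)c3)[C@@](C)([Si](C)(C)O)[C@H]2C)ccc1OCc1ccccc1
A1 | alternative 1 | (2R,4S,5S)-2,5-bis[4-(benzyloxy)-3-methoxyphenyl]-4-methyloxolan-3-one | COc1cc([C@H]2O[C@H](c3ccc(OCc4ccccc4)c(OC)c3)C(=O)[C@H]2C)ccc1OCc1ccccc1
A2 | alternative 2 | (1E,3E)-1,4-bis[4-(benzyloxy)-3-methoxyphenyl]-2,3-dimethylbuta-1,3-diene | COc1cc(/C=C(C)/C(C)=C/c2ccc(OCc3ccccc3)c(OC)c2)ccc1OCc1ccccc1
A3 | alternative 2 | (1R,2S,3E)-1,4-bis[4-(benzyloxy)-3-methoxyphenyl]-2,3-dimethylbut-3-ene-1,2-diol | O[C@H](c1ccc(OCc2ccccc2)c(OC)c1)[C@@](C)(O)/C(C)=C/c1ccc(OCc2ccccc2)c(OC)c1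
A4 | alternative 3 | (1R)-1-[4-(benzyloxy)-3-methoxyphenyl]-1-[(triethylsilyl)oxy]propan-2-one | CC[Si](CC)(CC)O[C@H](c1ccc(OCc2ccccc2)c(OC)c1)C(C)=O
A5 | alternative 3 | 1-(benzyloxy)-2-methoxy-4-[(1E)-prop-1-en-1-yl]benzene | C/C=C/c1ccc(OCc2ccccc2)c(OC)c1
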